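## Analysis of the target

Selaginellin has no fused ring system. Five six-membered carbocycles are joined by single bonds, one alkyne and one exocyclic double bond. The hub is a benzene, ring A, numbered here C1 to C6: C1 carries the diaryl methide carbon, C2 a 4-hydroxyphenyl group (ring B), C3 and C4 carry hydrogen, C5 carries CH2OH and C6 a (4-hydroxyphenyl)ethynyl group. The methide carbon bears a 4-hydroxyphenyl ring and a cyclohexa-2,5-dienone ring, a quinone methide of the fuchsone type.

There is no stereocentre. The exocyclic double bond has no geometry, because the dienone ring is symmetric and a proton shift exchanges the roles of the two oxygenated rings on the methide carbon.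

The sensitive groups are:
- the quinone methide, which accepts hydride and other nucleophiles and under acid is a diaryl carbenium ion that can attack ring B;
- the diaryl alkyne with an oxygen nucleophile next to it on C5, which is open to cyclisation under Lewis-acid or electrophilic activation and to hydrometalation;
- the benzylic alcohol and the three phenols.

The synthesis is hard because C5, C6, C1 and C2 are four adjacent substituted carbons with heavy crowding at C1 and C6. In addition, the C5 carbon must end as an alcohol while the carbon on C1 must pass through a ketone to accept its last aryl group.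

The strategy rests on one feature. C6, which bears the alkyne, lies between the substituted C1 and C5, and C5 has an unsubstituted neighbour, C4. C6 and C5 are therefore the ipso and the only free ortho position of an aryl iodide whose other ortho position is blocked.

## Retrosynthetic reasoning

**Target 21 to carbinol 19.** The quinone methide is the dehydrated form of tetrahydroxy carbinol 20, so the last operation only has to free four hydroxyl groups and remove water. In 19 the three phenols are methoxymethyl ethers and the primary alcohol is a silyl ether, so one treatment with dilute protic acid does all of this. Methyl ethers would be the simpler choice, but they were set aside. Their removal needs a boron trihalide or a hot nucleophile, which would turn the benzylic oxygen into a halide, add across an alkyne that has an oxygen nucleophile beside it, and drive the carbenium ion onto ring B.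

**Carbinol 19 to ketone 17 and aryllithium 18.** The bond between the methide carbon and one of its two equivalent oxygenated rings is cut. Either cut gives the same ketone, and the bond to the crowded ring A is left alone. The forward reaction is a single 1,2-addition of 18, made from bromide 4, to a diaryl ketone that cannot enolise.

**Ketone 17 back to keto ester 14.** The C5 carbon arrives at the carboxyl level, and no hydride reduces the ester while leaving the ketone intact. Both are therefore reduced (diol 15), the open primary alcohol is silylated (16), and the buried diaryl carbinol is reoxidised (17). These three steps are the price of the oxidation level that the key step delivers.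

**Keto ester 14 to iodide 8, anhydride 11 and alkyne 13.** This is the central disconnection: the C5–carboxyl bond and the C6–alkyne bond are cut together. They are cut here because C6 and C5 stand in the ipso/ortho relation of an aryl iodide, which a Catellani relay can use to functionalise both carbons in one operation. The gain is that the two most crowded bonds are made at once on an iodide that carries only the two easy substituents, and that geometry, not directing effects, fixes the positions. The forward reaction has to palladate C5–H, transfer the alkoxycarbonyl group of 11, expel the transient mediator and alkynylate C6, all faster than direct coupling of 8 with 13.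

**Iodide 8 to aldehyde 3 and Grignard reagent 5.** The C–I bond needed for the relay comes from bromide 7 by halide exchange. Ketone 7 comes from carbinol 6 by oxidation. Carbinol 6 is cut between the carbinol carbon and its oxygenated ring, giving aldehyde 3 and Grignard reagent 5, which is made from the same bromide 4 that later supplies 18.

**Aldehyde 3 to dibromide 1 and boronic acid 2.** The C2–ring B bond is cut by a Suzuki disconnection. The two C–Br bonds of 1 are equivalent, so the coupling is statistical. It is placed first so that any loss falls on the cheapest materials.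

**Reagents.** Anhydride 11 is cut at its anhydride oxygen into acid 9 and chloroformate 10. Alkyne 13 is the one-carbon homologue of aldehyde 12.

## Alternatives that were turned down

**Alternative 1:** Ring A is disconnected at C1–C6. In the forward key step an alkoxide base makes the doubly activated methylene of diketo malonate A2 acylate one of its own ester groups (a Claisen closure), giving the 2-aroylcyclohexane-1,3-dione A1.
- For: the precursors are cheap and acyclic, the stabilised triketone drives the closure, and the aroyl group on C1 and the ester on C5 arrive in place. Every step is of a long-known type, and on that point it is stronger than the chosen route.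
- Against: A1 is two oxidation levels below a benzene and must be dehydrogenated. The oxygens on C2 and C6, both ortho to the ketone and both chelated, must then be told apart so that ring B goes to one and the alkyne to the other. The C6 sulfonate would have to couple between two carbonyl groups.
- Comparison: five or six operations would be needed to reach the stage that 14 reaches in one. The chosen strategy gives unambiguous placement: the iodide fixes each site, and no pair of near-identical phenols has to be differentiated.

**Alternative 2:** Ring A is disconnected at C1–C2 and C5–C6. In the forward key step diene A5 adds across the ketone-conjugated triple bond of diynone A4, and a quinone oxidant aromatises the cyclohexadiene in the same pot to give ketone A3.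
- For: it is the most convergent plan. All four substituents arrive at once, and the C5 carbon is already a silylated alcohol. A3 corresponds to ketone 17, so steps 8 to 10 would fall away. On step economy after the key step it is stronger than the chosen route.
- Against: the orientation depends on the aryl terminus of A5 bonding to the carbon next to the carbonyl. The aryl group favours this, but the oxygenated alkyl group on the other terminus pulls the opposite way, so the outcome rests on a difference between two modest directors. The wrong isomer merely exchanges ring B and the silyloxymethyl group and would be hard to separate. A 1,4-disubstituted diene and a disubstituted alkyne also react slowly, while A4 is an acceptor that oligomerises on heating.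
- Comparison: the chosen strategy is three steps longer after the key step, but the ipso/ortho mechanism fixes where each group goes.

**Alternative 3:** Ring A is disconnected at C4–C5 and C1–C2. In the forward key step, under base, one methylene of keto diester A7 displaces dimethylamine from enaminone A8 and the other condenses with the aryl ketone, giving phenol A6 after loss of water.
- For: there are two cheap components, and ring B is in place without a cross-coupling. The C6 phenol is a handle for sulfonylation and Sonogashira coupling. Since the two oxygenated rings on the methide carbon are the same, the C1 ester could in principle take both in one double addition. On cost and on precedent of the individual reactions it is as strong as or stronger than the chosen route.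
- Against: the two methyl esters of A6 must be told apart, and the wrong one is the reactive one. The C5 ester, which must only be reduced, is open. The C1 ester, which must be attacked twice by an aryl nucleophile, lies between ring B and the C6 substituent and behaves like a 2,6-disubstituted benzoate. The ring-closing condensation onto an aryl ketone is also the slow step and can lose to O-cyclisation.
- Comparison: the chosen strategy brings the C1 carbon in as an aldehyde and gives it its first aryl group in step 2 while the position is still open. Only one addition to a ketone is left for the end.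

Key step: step 7

Assumption: 4-(methoxymethoxy)phenylboronic acid, 1-bromo-4-(methoxymethoxy)benzene and 4-(methoxymethoxy)benzaldehyde are treated as purchasable; each is otherwise one step from the parent phenol by methoxymethylation.

## Route

Step 1
Reactants: 1 2,6-dibromobenzaldehyde; 2 4-(methoxymethoxy)phenylboronic acid
Product: 3 2-bromo-6-[4-(methoxymethoxy)phenyl]benzaldehyde
Conditions: Pd(PPh3)4 (3 mol%), Na2CO3 (2 M aq.), toluene/EtOH, 80 °C; 1 in twofold excess, the surplus recovered
Reagents that add atoms: none
Why: Suzuki–Miyaura coupling at one of two equivalent C–Br bonds; an excess of the dibromide and a catalyst without bulky ligands should hold the reaction at mono-arylation, and the aldehyde and the acetal ether are inert to aqueous carbonate.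

Step 2
Reactants: 3 2-bromo-6-[4-(methoxymethoxy)phenyl]benzaldehyde; 4 1-bromo-4-(methoxymethoxy)benzene
Product: 6 [2-bromo-6-[4-(methoxymethoxy)phenyl]phenyl][4-(methoxymethoxy)phenyl]methanol (racemic), via aryl Grignard reagent 5 (not isolated)
Conditions: 4, Mg, THF, reflux; then 3, THF, 0 °C; sat. aq. NH4Cl
Reagents that add atoms: none
Why: Grignard addition to an aldehyde; an arylmagnesium bromide does not exchange with an aryl bromide at 0 °C, so the ring bromide survives. The carbinol centre forms racemic and is removed by the oxidation in step 3.

Step 3
Reactants: 6 [2-bromo-6-[4-(methoxymethoxy)phenyl]phenyl][4-(methoxymethoxy)phenyl]methanol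
Product: 7 [2-bromo-6-[4-(methoxymethoxy)phenyl]phenyl][4-(methoxymethoxy)phenyl]methanone
Conditions: Dess–Martin periodinane, CH2Cl2, rt
Reagents that add atoms: none
Why: Dess–Martin oxidation of a benzhydrol to the benzophenone under nearly neutral conditions that leave the acetal ethers and the aryl bromide untouched.

Step 4
Reactants: 7 [2-bromo-6-[4-(methoxymethoxy)phenyl]phenyl][4-(methoxymethoxy)phenyl]methanone
Product: 8 [2-iodo-6-[4-(methoxymethoxy)phenyl]phenyl][4-(methoxymethoxy)phenyl]methanone
Conditions: CuI (10 mol%), trans-N,N'-dimethylcyclohexane-1,2-diamine (20 mol%), NaI (2 equiv), 1,4-dioxane, 110 °C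
Reagents that add atoms: sodium iodide, [Na+].[I-]
Why: copper-catalysed aromatic Finkelstein exchange, driven by the low solubility of NaBr in dioxane; a diaryl ketone that cannot enolise and acetal ethers are tolerated.

Step 5
Reactants: 9 2,4,6-trimethylbenzoic acid; 10 2-methylpropyl carbonochloridate (isobutyl chloroformate)
Product: 11 2-methylpropyl 2,4,6-trimethylbenzoyl carbonate
Conditions: Et3N, CH2Cl2, 0 °C; filtered and concentrated
Reagents that add atoms: none
Why: standard formation of a mixed carboxylic–carbonic anhydride; the two ortho methyl groups shield the aroyl carbonyl, so the reagent can be handled and later transfers only its alkoxycarbonyl half.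

Step 6
Reactants: 12 4-(methoxymethoxy)benzaldehyde
Product: 13 1-ethynyl-4-(methoxymethoxy)benzene
Conditions: dimethyl (1-diazo-2-oxopropyl)phosphonate, K2CO3, MeOH, rt
Reagents that add atoms: dimethyl (1-diazo-2-oxopropyl)phosphonate, COP(=O)(OC)C(=[N+]=[N-])C(C)=O
Why: Ohira–Bestmann (Seyferth–Gilbert) homologation of an aryl aldehyde to the terminal alkyne; basic methanol does not touch the acetal ether.

Step 7
Reactants: 8 [2-iodo-6-[4-(methoxymethoxy)phenyl]phenyl][4-(methoxymethoxy)phenyl]methanone; 11 2-methylpropyl 2,4,6-trimethylbenzoyl carbonate; 13 1-ethynyl-4-(methoxymethoxy)benzene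
Product: 14 2-methylpropyl 3-[4-(methoxymethoxy)benzoyl]-4-[4-(methoxymethoxy)phenyl]-2-{[4-(methoxymethoxy)phenyl]ethynyl}benzoate
Conditions: Pd(OAc)2 (10 mol%), tri(2-furyl)phosphine (25 mol%), norbornene (1 equiv), Cs2CO3 (3 equiv), 11 (2 equiv), toluene, 100 °C; 13 (1.5 equiv) added over several hours
Reagents that add atoms: none
Why: Proposed new method: the closest known reactions are the palladium/norbornene ortho C–H alkoxycarbonylation of aryl iodides with carboxylic–carbonic anhydrides, terminated so far by Heck coupling or by hydride, and the ipso alkynylation by terminal alkynes that ends ortho-alkylation and ortho-amination relays; the proposal joins the two. Zerovalent palladium inserts into the C6–I bond of 8, norbornene inserts into the aryl–palladium bond, and carbonate-assisted C–H palladation at C5 closes a five-membered aryl–norbornyl palladacycle of divalent palladium. Anhydride 11 adds oxidatively through its carbonate C–O bond, since the trimethylbenzoyl carbonyl is shielded, and reductive elimination from tetravalent palladium forms the C5–carboxyl bond. With both positions next to C6 now filled, β-carbon elimination expels norbornene, and the aryl–palladium species at C6 takes up alkyne 13 by carbonate-assisted deprotonation and forms the C6–alkyne bond by reductive elimination. No ring is closed and no stereocentre is formed. The step needs site selectivity, which the substrate supplies because C5–H is the only hydrogen ortho to iodine and its neighbour C4 is unsubstituted, and it needs the aroyl group on C1 to force norbornene out before the alkyne couples. It also needs the relay to outrun direct coupling of 8 with 13, for which norbornene insertion should be faster than copper-free alkynylation and 13 is kept at low concentration.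

Step 8
Reactants: 14 2-methylpropyl 3-[4-(methoxymethoxy)benzoyl]-4-[4-(methoxymethoxy)phenyl]-2-{[4-(methoxymethoxy)phenyl]ethynyl}benzoate
Product: 15 {3-(hydroxymethyl)-6-[4-(methoxymethoxy)phenyl]-2-{[4-(methoxymethoxy)phenyl]ethynyl}phenyl}[4-(methoxymethoxy)phenyl]methanol (racemic)
Conditions: LiAlH4, THF, 0 °C, short reaction time; Fieser work-up
Reagents that add atoms: none
Why: hydride reduction of the ester to the primary alcohol and of the diaryl ketone to the benzhydrol; hydroalumination of a diaryl alkyne next to a benzylic alkoxide needs heating and should not occur at 0 °C. The carbinol centre is racemic and is erased in step 10.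

Step 9
Reactants: 15 {3-(hydroxymethyl)-6-[4-(methoxymethoxy)phenyl]-2-{[4-(methoxymethoxy)phenyl]ethynyl}phenyl}[4-(methoxymethoxy)phenyl]methanol
Product: 16 {3-({[tert-butyl(dimethyl)silyl]oxy}methyl)-6-[4-(methoxymethoxy)phenyl]-2-{[4-(methoxymethoxy)phenyl]ethynyl}phenyl}[4-(methoxymethoxy)phenyl]methanol (racemic)
Conditions: TBSCl (1.1 equiv), imidazole, CH2Cl2, 0 °C
Reagents that add atoms: tert-butyl(chloro)dimethylsilane, CC(C)(C)[Si](C)(C)Cl
Why: silylation distinguishes the open primary benzylic alcohol from the secondary carbinol, which is buried between ring B and the alkyne.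

Step 10
Reactants: 16 {3-({[tert-butyl(dimethyl)silyl]oxy}methyl)-6-[4-(methoxymethoxy)phenyl]-2-{[4-(methoxymethoxy)phenyl]ethynyl}phenyl}[4-(methoxymethoxy)phenyl]methanol
Product: 17 {3-({[tert-butyl(dimethyl)silyl]oxy}methyl)-6-[4-(methoxymethoxy)phenyl]-2-{[4-(methoxymethoxy)phenyl]ethynyl}phenyl}[4-(methoxymethoxy)phenyl]methanone
Conditions: Dess–Martin periodinane, CH2Cl2, rt
Reagents that add atoms: none
Why: Dess–Martin oxidation restores the benzophenone; the silyl ether, the acetal ethers and the alkyne are not affected.

Step 11
Reactants: 17 {3-({[tert-butyl(dimethyl)silyl]oxy}methyl)-6-[4-(methoxymethoxy)phenyl]-2-{[4-(methoxymethoxy)phenyl]ethynyl}phenyl}[4-(methoxymethoxy)phenyl]methanone; 4 1-bromo-4-(methoxymethoxy)benzene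
Product: 19 {3-({[tert-butyl(dimethyl)silyl]oxy}methyl)-6-[4-(methoxymethoxy)phenyl]-2-{[4-(methoxymethoxy)phenyl]ethynyl}phenyl}bis[4-(methoxymethoxy)phenyl]methanol, via aryllithium 18 (not isolated)
Conditions: 4, n-BuLi, THF, −78 °C; then 17, −78 to 0 °C; sat. aq. NH4Cl
Reagents that add atoms: none
Why: bromine–lithium exchange, then 1,2-addition of the aryllithium to a ketone that cannot enolise; the linear alkyne on one flank leaves the carbonyl accessible. No stereocentre arises, because the two aryl groups on the carbinol carbon are identical.

Step 12
Reactants: 19 {3-({[tert-butyl(dimethyl)silyl]oxy}methyl)-6-[4-(methoxymethoxy)phenyl]-2-{[4-(methoxymethoxy)phenyl]ethynyl}phenyl}bis[4-(methoxymethoxy)phenyl]methanol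
Product: 21 selaginellin, 4-{[3-(hydroxymethyl)-6-(4-hydroxyphenyl)-2-[(4-hydroxyphenyl)ethynyl]phenyl](4-hydroxyphenyl)methylidene}cyclohexa-2,5-dien-1-one, via tetrahydroxy carbinol 20 (not isolated)
Conditions: HCl (3 M aq.), MeOH/THF, 40 °C; then aq. NaHCO3 to pH 6–7
Reagents that add atoms: none
Why: acid-catalysed acetal exchange, in which methanol takes up the methoxymethyl groups, and silyl ether solvolysis free the four hydroxyl groups. The 4-hydroxyphenyl carbinol then ionises and loses water, and on neutralisation the cation gives up a phenolic proton to form the conjugated quinone methide, which should be the preferred form.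

## Compound list

1 | 2,6-dibromobenzaldehyde | O=Cc1c(Br)cccc1Br | starting material
2 | 4-(methoxymethoxy)phenylboronic acid | COCOc1ccc(cc1)B(O)O | starting material
3 | 2-bromo-6-[4-(methoxymethoxy)phenyl]benzaldehyde | O=Cc1c(Br)cccc1-c1ccc(OCOC)cc1 | intermediate
4 | 1-bromo-4-(methoxymethoxy)benzene | COCOc1ccc(Br)cc1 | starting material
5 | 4-(methoxymethoxy)phenylmagnesium bromide | COCOc1ccc([Mg]Br)cc1 | intermediate
6 | [2-bromo-6-[4-(methoxymethoxy)phenyl]phenyl][4-(methoxymethoxy)phenyl]methanol (racemic) | OC(c1ccc(OCOC)cc1)c1c(Br)cccc1-c1ccc(OCOC)cc1 | intermediate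
7 | [2-bromo-6-[4-(methoxymethoxy)phenyl]phenyl][4-(methoxymethoxy)phenyl]methanone | O=C(c1ccc(OCOC)cc1)c1c(Br)cccc1-c1ccc(OCOC)cc1 | intermediate
8 | [2-iodo-6-[4-(methoxymethoxy)phenyl]phenyl][4-(methoxymethoxy)phenyl]methanone | O=C(c1ccc(OCOC)cc1)c1c(I)cccc1-c1ccc(OCOC)cc1 | intermediate
9 | 2,4,6-trimethylbenzoic acid | Cc1cc(C)c(C(=O)O)c(C)c1 | starting material
10 | 2-methylpropyl carbonochloridate (isobutyl chloroformate) | CC(C)COC(=O)Cl | starting material
11 | 2-methylpropyl 2,4,6-trimethylbenzoyl carbonate | CC(C)COC(=O)OC(=O)c1c(C)cc(C)cc1C | intermediate
12 | 4-(methoxymethoxy)benzaldehyde | COCOc1ccc(C=O)cc1 | starting material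
13 | 1-ethynyl-4-(methoxymethoxy)benzene | COCOc1ccc(C#C)cc1 | intermediate
14 | 2-methylpropyl 3-[4-(methoxymethoxy)benzoyl]-4-[4-(methoxymethoxy)phenyl]-2-{[4-(methoxymethoxy)phenyl]ethynyl}benzoate | CC(C)COC(=O)c1ccc(-c2ccc(OCOC)cc2)c(C(=O)c2ccc(OCOC)cc2)c1C#Cc1ccc(OCOC)cc1 | intermediate
15 | {3-(hydroxymethyl)-6-[4-(methoxymethoxy)phenyl]-2-{[4-(methoxymethoxy)phenyl]ethynyl}phenyl}[4-(methoxymethoxy)phenyl]methanol (racemic) | OCc1ccc(-c2ccc(OCOC)cc2)c(C(O)c2ccc(OCOC)cc2)c1C#Cc1ccc(OCOC)cc1 | intermediate
16 | {3-({[tert-butyl(dimethyl)silyl]oxy}methyl)-6-[4-(methoxymethoxy)phenyl]-2-{[4-(methoxymethoxy)phenyl]ethynyl}phenyl}[4-(methoxymethoxy)phenyl]methanol (racemic) | CC(C)(C)[Si](C)(C)OCc1ccc(-c2ccc(OCOC)cc2)c(C(O)c2ccc(OCOC)cc2)c1C#Cc1ccc(OCOC)cc1 | intermediate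
17 | {3-({[tert-butyl(dimethyl)silyl]oxy}methyl)-6-[4-(methoxymethoxy)phenyl]-2-{[4-(methoxymethoxy)phenyl]ethynyl}phenyl}[4-(methoxymethoxy)phenyl]methanone | CC(C)(C)[Si](C)(C)OCc1ccc(-c2ccc(OCOC)cc2)c(C(=O)c2ccc(OCOC)cc2)c1C#Cc1ccc(OCOC)cc1 | intermediate
18 | 4-(methoxymethoxy)phenyllithium | [Li]c1ccc(OCOC)cc1 | intermediate
19 | {3-({[tert-butyl(dimethyl)silyl]oxy}methyl)-6-[4-(methoxymethoxy)phenyl]-2-{[4-(methoxymethoxy)phenyl]ethynyl}phenyl}bis[4-(methoxymethoxy)phenyl]methanol | CC(C)(C)[Si](C)(C)OCc1ccc(-c2ccc(OCOC)cc2)c(C(O)(c2ccc(OCOC)cc2)c2ccc(OCOC)cc2)c1C#Cc1ccc(OCOC)cc1 | intermediate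
20 | [3-(hydroxymethyl)-6-(4-hydroxyphenyl)-2-[(4-hydroxyphenyl)ethynyl]phenyl]bis(4-hydroxyphenyl)methanol | OCc1ccc(-c2ccc(O)cc2)c(C(O)(c2ccc(O)cc2)c2ccc(O)cc2)c1C#Cc1ccc(O)cc1 | intermediate
21 | selaginellin | O=C1C=CC(=C(c2ccc(O)cc2)c2c(-c3ccc(O)cc3)ccc(CO)c2C#Cc2ccc(O)cc2)C=C1 | target

## Step count and least certain steps

Total: 12 steps. Longest linear sequence: 10 steps (1, 2, 3, 4, 7, 8, 9, 10, 11, 12); steps 5 and 6 are one-step side branches.

**Step 7 (key step, proposed new method).**
- What may go wrong: the aryl–palladium intermediate may couple with the alkyne before norbornene inserts, giving alkynylation without carboxylation. The aryl–palladium bond may attack the neighbouring aroyl ring by intramolecular C–H arylation. After carboxylation, the aryl–palladium species sits between an ester and a ketone, and protonation may overtake its slow alkynylation. The anhydride may also be consumed by acyl transfer to the alkyne.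
- Fallback by known chemistry, from 8 and 11, returning at 14: the relay is run with tert-butyl acrylate in place of 13, the Heck termination with which the ortho-alkoxycarbonylation is established. This gives 2-methylpropyl 2-[(E)-3-tert-butoxy-3-oxoprop-1-en-1-yl]-3-[4-(methoxymethoxy)benzoyl]-4-[4-(methoxymethoxy)phenyl]benzoate F1. Lemieux–Johnson cleavage (OsO4 cat., NaIO4, 2,6-lutidine, dioxane/water) gives 2-methylpropyl 2-formyl-3-[4-(methoxymethoxy)benzoyl]-4-[4-(methoxymethoxy)phenyl]benzoate F2. Ohira–Bestmann homologation (Cs2CO3, 2-methylpropan-1-ol/THF, so that any ester exchange is degenerate) gives 2-methylpropyl 2-ethynyl-3-[4-(methoxymethoxy)benzoyl]-4-[4-(methoxymethoxy)phenyl]benzoate F3. Sonogashira coupling of F3 with 4 (PdCl2(PPh3)2, CuI, Et3N, 70 °C) gives 14.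

**Step 12.**
- What may go wrong: the diaryl carbenium ion formed under acid may close onto ring B by Friedel–Crafts attack. The C5 hydroxymethyl oxygen may add to the acid-activated, electron-rich alkyne. Formaldehyde equivalents may be captured by the free phenols.
- Fallback, from 17, returning at 20 and so at 21: the acetals are removed while the methide carbon is still a ketone and cannot ionise (HCl, MeOH/THF), giving [3-(hydroxymethyl)-6-(4-hydroxyphenyl)-2-[(4-hydroxyphenyl)ethynyl]phenyl](4-hydroxyphenyl)methanone F4. Full silylation (TBSCl in excess, imidazole, DMF) gives the tetrakis(tert-butyldimethylsilyl) ether of that ketone F5. (4-Bromophenoxy)(tert-butyl)dimethylsilane and n-BuLi at −78 °C give 4-[(tert-butyldimethylsilyl)oxy]phenyllithium F6, which adds to F5 to give the pentasilylated triaryl carbinol F7. Bu4NF buffered with AcOH in THF removes all five silyl groups to give 20, which loses water to 21 without strong acid.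

**Step 4.**
- What may go wrong: halide exchange at the hindered position next to the aroyl group may stop short of completion, leaving bromide that is inert in step 7 and hard to separate.
- Fallback, from 6, returning at 8: carbinol 6 is treated with n-BuLi (2.1 equiv, THF, −78 °C), which forms the alkoxide and then exchanges bromine for lithium, and iodine is added to give [2-iodo-6-[4-(methoxymethoxy)phenyl]phenyl][4-(methoxymethoxy)phenyl]methanol F8. Dess–Martin oxidation of F8 gives 8.

**Step 1.**
- What may go wrong: a second arylation at the remaining C–Br bond, which lowers the mono-coupling selectivity and complicates separation.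
- Fallback, from 2, returning at 3: 1-bromo-3-iodobenzene is deprotonated between the halogens (LiN(iPr)2, THF, −78 °C) and formylated with DMF to give 2-bromo-6-iodobenzaldehyde F9. Suzuki coupling of F9 with 2 (Pd(PPh3)4, Na2CO3, 40 °C) takes place at the C–I bond only and gives 3, so halogen identity replaces stoichiometry as the control.

## Further compounds

F1 | step 7 | 2-methylpropyl 2-[(E)-3-tert-butoxy-3-oxoprop-1-en-1-yl]-3-[4-(methoxymethoxy)benzoyl]-4-[4-(methoxymethoxy)phenyl]benzoate | CC(C)COC(=O)c1ccc(-c2ccc(OCOC)cc2)c(C(=O)c2ccc(OCOC)cc2)c1/C=C/C(=O)OC(C)(C)C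
F2 | step 7 | 2-methylpropyl 2-formyl-3-[4-(methoxymethoxy)benzoyl]-4-[4-(methoxymethoxy)phenyl]benzoate | CC(C)COC(=O)c1ccc(-c2ccc(OCOC)cc2)c(C(=O)c2ccc(OCOC)cc2)c1C=O
F3 | step 7 | 2-methylpropyl 2-ethynyl-3-[4-(methoxymethoxy)benzoyl]-4-[4-(methoxymethoxy)phenyl]benzoate | CC(C)COC(=O)c1ccc(-c2ccc(OCOC)cc2)c(C(=O)c2ccc(OCOC)cc2)c1C#C
F4 | step 12 | [3-(hydroxymethyl)-6-(4-hydroxyphenyl)-2-[(4-hydroxyphenyl)ethynyl]phenyl](4-hydroxyphenyl)methanone | OCc1ccc(-c2ccc(O)cc2)c(C(=O)c2ccc(O)cc2)c1C#Cc1ccc(O)cc1
F5 | step 12 | tetrakis(tert-butyldimethylsilyl) ether of F4 | CC(C)(C)[Si](C)(C)OCc1ccc(-c2ccc(O[Si](C)(C)C(C)(C)C)cc2)c(C(=O)c2ccc(O[Si](C)(C)C(C)(C)C)cc2)c1C#Cc1ccc(O[Si](C)(C)C(C)(C)C)cc1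
F6 | step 12 | 4-[(tert-butyldimethylsilyl)oxy]phenyllithium | [Li]c1ccc(O[Si](C)(C)C(C)(C)C)cc1
F7 | step 12 | pentakis(tert-butyldimethylsilyl) ether of carbinol 20 (tertiary hydroxyl free) | CC(C)(C)[Si](C)(C)OCc1ccc(-c2ccc(O[Si](C)(C)C(C)(C)C)cc2)c(C(O)(c2ccc(O[Si](C)(C)C(C)(C)C)cc2)c2ccc(O[Si](C)(C)C(C)(C)C)cc2)c1C#Cc1ccc(O[Si](C)(C)C(C)(C)C)cc1
F8 | step 4 | [2-iodo-6-[4-(methoxymethoxy)phenyl]phenyl][4-(methoxymethoxy)phenyl]methanol (racemic) | OC(c1ccc(OCOC)cc1)c1c(I)cccc1-c1ccc(OCOC)cc1
F9 | step 1 | 2-bromo-6-iodobenzaldehyde | O=Cc1c(Br)cccc1I
A1 | alternative 1 | methyl 4-hydroxy-3-(4-methoxybenzoyl)-2-oxocyclohex-3-ene-1-carboxylate (racemic, one enol form) | COC(=O)C1CCC(O)=C(C(=O)c2ccc(OC)cc2)C1=O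
A2 | alternative 1 | dimethyl 2-[5-(4-methoxyphenyl)-3,5-dioxopentyl]propanedioate | COC(=O)C(CCC(=O)CC(=O)c1ccc(OC)cc1)C(=O)OC
A3 | alternative 2 | [3-({[tert-butyl(dimethyl)silyl]oxy}methyl)-6-(4-methoxyphenyl)-2-[(4-methoxyphenyl)ethynyl]phenyl](4-methoxyphenyl)methanone | COc1ccc(cc1)C(=O)c1c(-c2ccc(OC)cc2)ccc(CO[Si](C)(C)C(C)(C)C)c1C#Cc1ccc(OC)cc1
A4 | alternative 2 | 1,5-bis(4-methoxyphenyl)penta-2,4-diyn-1-one | COc1ccc(cc1)C(=O)C#CC#Cc1ccc(OC)cc1
A5 | alternative 2 | tert-butyl{[(2E,4E)-5-(4-methoxyphenyl)penta-2,4-dien-1-yl]oxy}dimethylsilane | COc1ccc(/C=C/C=C/CO[Si](C)(C)C(C)(C)C)cc1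
A6 | alternative 3 | dimethyl 2-hydroxy-4-(4-methoxyphenyl)benzene-1,3-dicarboxylate | COC(=O)c1ccc(-c2ccc(OC)cc2)c(C(=O)OC)c1O
A7 | alternative 3 | dimethyl 3-oxopentanedioate | COC(=O)CC(=O)CC(=O)OC
A8 | alternative 3 | (2E)-3-(dimethylamino)-1-(4-methoxyphenyl)prop-2-en-1-one | COc1ccc(cc1)C(=O)/C=C/N(C)C
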